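**Retrosynthetic overview**
1. Numbering used: ring A = C1–C5 and C10 (C1 carbinol; C4 quaternary, carrying CH3 and the lactone carbonyl C19); seven-membered ring B = C5–C6–C7–C8–C9–C20–C10; ring C = C8, C9, C11–C14 (O on C11, C12, C14; isopropyl on C13); lactone = C19–O–C6–C5–C4.
2. Endgame: the C1 carbinol comes from a C1 ketone (Luche reduction, substrate control), and the hydroxyquinone ring C from an 11,12,14-trimethoxyarene (BBr3, then air).
3. Key disconnection: C5–C6 and C7–C8 are cut together, as a formal (5+2) annulation of the two-carbon unit C6–C7 onto the five-atom unit C8–C9–C20–C10–C5; this closes the lactone ring and ring B at once, sets C5 and installs both the C10=C20 and C6=C7 double bonds.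
4. Enabling feature: the enol γ-lactone C19(=O)–O–C6=C7 is the enol ester of the C19 acid with hydroxyacetaldehyde, so C6 is an enamine-nucleophilic α-carbon and C7 an aldehyde carbon; C5 is the β-carbon of a C1 enone in ring A, and C8 is the only free position of ring C, para to O12 and ortho to O14.
5. The annulation precursor is a Morita–Baylis–Hillman adduct (C10–C20 bond) of a ring A cyclohexenone ester and a ring C aldehyde; ring order: ring C (purchased arene), ring A (enantioselective Diels–Alder, sets C4), then lactone ring and ring B together.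

Key step: step 10

Remark: the sense of induction of the hydrogen-bond-catalysed Diels–Alder reaction in step 4 is assumed to follow the catalyst antipode; the antipode that delivers the (S)-aldehyde is the one used.
Remark: the carbinol/acetoxy carbon C20 in 11–13 is a mixture of epimers; this is harmless because C20 becomes sp2 in step 10.

**Step 1**
Reactants: 1 1,2,4-trimethoxybenzene
Product: 2 2-(2,3,6-trimethoxyphenyl)propan-2-ol
Conditions: n-BuLi, THF, 0 °C; acetone, −78 → 23 °C; H2O
Reagents that add atoms: acetone, CC(C)=O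
Why: Directed ortho-metalation should occur at the position flanked by two methoxy groups, and the aryllithium adds 1,2 to acetone.

**Step 2**
Reactants: 2 2-(2,3,6-trimethoxyphenyl)propan-2-ol
Product: 3 1,2,4-trimethoxy-3-(propan-2-yl)benzene
Conditions: Et3SiH, CF3CO2H, CH2Cl2, 0 → 23 °C
Reagents that add atoms: none
Why: Ionic hydrogenation: acid ionises the tertiary benzylic alcohol to a cation stabilised by two ortho methoxy groups, and the silane delivers hydride.

**Step 3**
Reactants: 3 1,2,4-trimethoxy-3-(propan-2-yl)benzene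
Product: 4 4-isopropyl-2,3,5-trimethoxybenzaldehyde
Conditions: n-BuLi, TMEDA, Et2O, 0 → 23 °C; DMF, −78 → 0 °C; H2O
Reagents that add atoms: N,N-dimethylformamide, CN(C)C=O
Why: Directed ortho-metalation should take place next to the C1 methoxy group (one ortho and two meta methoxy groups) and not next to the C4 methoxy group, which is buttressed by the isopropyl group; DMF then formylates the aryllithium at the future C9.

**Step 4**
Reactants: 5 (E)-3-(tert-butyldimethylsilyloxy)-N,N-dimethylbuta-1,3-dien-1-amine; 6 methacrolein
Product: 8 (S)-1-methyl-4-oxocyclohex-2-ene-1-carbaldehyde, via endo cycloadduct 7 (not isolated)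
Conditions: (4R,5R)-2,2-dimethyl-α,α,α′,α′-tetra(1-naphthyl)-1,3-dioxolane-4,5-dimethanol (20 mol %, antipode as in the remark), toluene, −80 °C; then AcCl, CH2Cl2/Et2O, −78 °C
Reagents that add atoms: none
Why: Hydrogen-bond-catalysed enantioselective Diels–Alder reaction of the aminosiloxy diene with the diol-activated enal (endo, amino carbon bonding to the α-carbon) sets the quaternary centre C4 under catalyst control, and acetyl chloride then triggers loss of the amine and the silyl group to give the enone.

**Step 5**
Reactants: 8 (S)-1-methyl-4-oxocyclohex-2-ene-1-carbaldehyde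
Product: 9 (S)-1-methyl-4-oxocyclohex-2-ene-1-carboxylic acid
Conditions: NaClO2, NaH2PO4, 2-methyl-2-butene, t-BuOH/H2O, 0 → 23 °C
Reagents that add atoms: sodium chlorite, [Na+].[O-]Cl=O
Why: Pinnick oxidation is selective for the aldehyde, and the alkene scavenger keeps HOCl away from the enone.

**Step 6**
Reactants: 9 (S)-1-methyl-4-oxocyclohex-2-ene-1-carboxylic acid
Product: 10 allyl (S)-1-methyl-4-oxocyclohex-2-ene-1-carboxylate
Conditions: allyl bromide, K2CO3, DMF, 23 °C
Reagents that add atoms: allyl bromide, C=CCBr
Why: SN2 O-alkylation of the carboxylate installs the allyl group as the latent C6–C7 hydroxyacetaldehyde unit.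

**Step 7**
Reactants: 10 allyl (S)-1-methyl-4-oxocyclohex-2-ene-1-carboxylate; 4 4-isopropyl-2,3,5-trimethoxybenzaldehyde
Product: 11 allyl (1S)-3-[hydroxy(4-isopropyl-2,3,5-trimethoxyphenyl)methyl]-1-methyl-4-oxocyclohex-2-ene-1-carboxylate (carbinol epimers)
Conditions: PBu3 (0.3 equiv), 1,1′-bi-2-naphthol (0.15 equiv), THF, 23 °C
Reagents that add atoms: none
Why: Morita–Baylis–Hillman reaction: reversible phosphine addition to the enone β-carbon gives an enolate that adds to the hydrogen-bond-activated aldehyde and releases the catalyst, forming the C10–C20 bond.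

**Step 8**
Reactants: 11 Morita–Baylis–Hillman alcohol
Product: 12 allyl (1S)-3-[acetoxy(4-isopropyl-2,3,5-trimethoxyphenyl)methyl]-1-methyl-4-oxocyclohex-2-ene-1-carboxylate
Conditions: Ac2O, pyridine, DMAP (cat.), CH2Cl2, 0 → 23 °C
Reagents that add atoms: acetic anhydride, CC(=O)OC(C)=O
Why: DMAP-catalysed acylation turns the C20 hydroxyl into the leaving group needed for the elimination in step 10.

**Step 9**
Reactants: 12 allyl ester acetate
Product: 13 2-oxoethyl (1S)-3-[acetoxy(4-isopropyl-2,3,5-trimethoxyphenyl)methyl]-1-methyl-4-oxocyclohex-2-ene-1-carboxylate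
Conditions: OsO4 (2 mol %), NaIO4, 2,6-lutidine, dioxane/H2O, 23 °C
Reagents that add atoms: sodium periodate, [Na+].[O-]I(=O)(=O)=O (terminal oxidant; the aldehyde oxygen is delivered through OsO4)
Why: Lemieux–Johnson oxidation: the terminal allyl alkene should be dihydroxylated much faster than the hindered, electron-poor enone, and periodate cleaves the diol to the O-acylated hydroxyacetaldehyde.

**Step 10**
Reactants: 13 2-oxoethyl ester acetate
Product: 16 tetracyclic keto enol lactone (4S,5R)-11,12,14-trimethoxy-1-oxoicetexa-6,8,11,13,10(20)-pentaen-19,6-olide, via lactone aldehyde 14 (not isolated), via benzylic alcohol 15 (not isolated)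
Conditions: pyrrolidine (0.3 equiv), CF3CO2H (0.3 equiv), CHCl3 (0.01 M), Ar, 23 °C until 13 is consumed; then CF3CO2H (10 equiv), 45 °C
Reagents that add atoms: none
Why: Proposed new method: the amine salt converts the O-acylated hydroxyacetaldehyde unit of 13 into its enamine, whose α-carbon C6 adds to C5 of the ring A enone (5-exo-trig, closing the γ-lactone through a C–C bond), the enolate expels acetate from C20 (E1cB) to give the (E)-arylidene ketone 14, and the iminium or protonated aldehyde carbon C7 is then attacked by C8 of ring C (7-exo-trig Friedel–Crafts closure of ring B) before loss of water or amine from 15 across C6–C7 gives the enol lactone 16. The closest known reaction types are the amine-catalysed intramolecular Michael addition of aldehydes to enones, the SN2′ substitution of Morita–Baylis–Hillman acetates by enamines and the Bradsher-type (Pictet–Spengler-like) cyclodehydration of aryl-tethered aldehydes; their merger into one formal (5+2) annulation is the new element. The only new stereocentre, C5, is set by the C4 quaternary centre, because the nucleophile is tethered through the C19 ester and can reach C5 only on the face that gives the cis-fused lactone (axial attack on the enone, syn to C19). Site selectivity is needed at C5 over C20 and at C8 on the arene: C5 is the only conjugate position and gives the five-membered ring, and C8 is the sole unsubstituted arene carbon, para to the C12 and ortho to the C14 methoxy group, held next to C7 by the (E)-C10=C20 bond. Strong acid is added only after the acetate has been consumed, so that the benzylic acetate cannot ionise, and reversible side reactions (aldol of C7 with the C2 enol, C6 epimerisation) should funnel to 16 because only the Friedel–Crafts/dehydration branch is irreversible.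

**Step 11**
Reactants: 16 tetracyclic keto enol lactone
Product: 18 (4S,5R)-12-hydroxy-1,11,14-trioxoicetexa-6,8,12,10(20)-tetraen-19,6-olide, via triol ketone 17 (not isolated)
Conditions: BBr3, CH2Cl2, −78 → 0 °C; H2O; then air, EtOAc/pH 7 buffer, 23 °C
Reagents that add atoms: none
Why: BBr3 cleaves the three aryl methyl ethers at low temperature, where the lactone and the enone should survive, and the resulting 1,2,4-benzenetriol autoxidises in air to the 2-hydroxy-1,4-benzoquinone.

**Step 12**
Reactants: 18 1-oxo hydroxyquinone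
Product: 20 (1R,4S,5R)-1,12-dihydroxy-11,14-dioxoicetexa-6,8,12,10(20)-tetraen-19,6-olide, via triol alcohol 19 (not isolated)
Conditions: NaBH4, CeCl3·7H2O, MeOH/THF, −78 °C; pH 7 phosphate buffer; air, 23 °C
Reagents that add atoms: none
Why: Luche reduction should give clean 1,2-reduction of the enone with hydride attacking C1 from the face of C4–CH3 and C5–H, opposite the pseudo-axial C5–C6 bond, which places the hydroxyl cis to the lactone (1R); the quinone, reduced at the same time, is re-formed by air on work-up.

**Compound list**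
1 | 1,2,4-trimethoxybenzene | COc1ccc(OC)c(OC)c1 | starting material
2 | 2-(2,3,6-trimethoxyphenyl)propan-2-ol | COc1ccc(OC)c(C(C)(C)O)c1OC | intermediate
3 | 1,2,4-trimethoxy-3-(propan-2-yl)benzene | COc1ccc(OC)c(C(C)C)c1OC | intermediate
4 | 4-isopropyl-2,3,5-trimethoxybenzaldehyde | O=Cc1cc(OC)c(C(C)C)c(OC)c1OC | intermediate
5 | (E)-3-(tert-butyldimethylsilyloxy)-N,N-dimethylbuta-1,3-dien-1-amine | CN(C)/C=C/C(=C)O[Si](C)(C)C(C)(C)C | starting material
6 | methacrolein | CC(=C)C=O | starting material
7 | endo cycloadduct, 4-(tert-butyldimethylsilyloxy)-2-(dimethylamino)-1-methylcyclohex-3-ene-1-carbaldehyde (formyl and dimethylamino cis; quaternary centre as in 8) | C[C@@]1(C=O)[C@H](N(C)C)C=C(O[Si](C)(C)C(C)(C)C)CC1 | intermediate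
8 | (S)-1-methyl-4-oxocyclohex-2-ene-1-carbaldehyde | C[C@@]1(C=O)C=CC(=O)CC1 | intermediate
9 | (S)-1-methyl-4-oxocyclohex-2-ene-1-carboxylic acid | C[C@@]1(C(=O)O)C=CC(=O)CC1 | intermediate
10 | allyl (S)-1-methyl-4-oxocyclohex-2-ene-1-carboxylate | C=CCOC(=O)[C@]1(C)C=CC(=O)CC1 | intermediate
11 | allyl (1S)-3-[hydroxy(4-isopropyl-2,3,5-trimethoxyphenyl)methyl]-1-methyl-4-oxocyclohex-2-ene-1-carboxylate (carbinol epimers) | C=CCOC(=O)[C@]1(C)C=C(C(O)c2cc(OC)c(C(C)C)c(OC)c2OC)C(=O)CC1 | intermediate
12 | allyl (1S)-3-[acetoxy(4-isopropyl-2,3,5-trimethoxyphenyl)methyl]-1-methyl-4-oxocyclohex-2-ene-1-carboxylate (epimers at the acetoxy carbon) | C=CCOC(=O)[C@]1(C)C=C(C(OC(C)=O)c2cc(OC)c(C(C)C)c(OC)c2OC)C(=O)CC1 | intermediate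
13 | 2-oxoethyl (1S)-3-[acetoxy(4-isopropyl-2,3,5-trimethoxyphenyl)methyl]-1-methyl-4-oxocyclohex-2-ene-1-carboxylate (epimers at the acetoxy carbon) | O=CCOC(=O)[C@]1(C)C=C(C(OC(C)=O)c2cc(OC)c(C(C)C)c(OC)c2OC)C(=O)CC1 | intermediate
14 | cis-fused lactone aldehyde (4S,5R; C6 epimers): ring A 1-ketone with (E)-C10=C20 4-isopropyl-2,3,5-trimethoxybenzylidene group and the C19–O–C6(CHO)–C5 γ-lactone | O=CC1OC(=O)[C@@]2(C)CCC(=O)/C(=C/c3cc(OC)c(C(C)C)c(OC)c3OC)[C@@H]12 | intermediate
15 | benzylic alcohol, 7-hydroxy-6,7-dihydro form of 16 (4S,5R; C6 and C7 epimers) | CC(C)c1c(OC)c(OC)c2c(C(O)C3OC(=O)[C@@]4(C)CCC(=O)C(=C2)[C@@H]34)c1OC | intermediate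
16 | (4S,5R)-11,12,14-trimethoxy-1-oxoicetexa-6,8,11,13,10(20)-pentaen-19,6-olide | CC(C)c1c(OC)c(OC)c2c(C=C3OC(=O)[C@@]4(C)CCC(=O)C(=C2)[C@@H]34)c1OC | intermediate
17 | triol ketone, (4S,5R)-11,12,14-trihydroxy-1-oxoicetexa-6,8,11,13,10(20)-pentaen-19,6-olide | CC(C)c1c(O)c(O)c2c(C=C3OC(=O)[C@@]4(C)CCC(=O)C(=C2)[C@@H]34)c1O | intermediate
18 | (4S,5R)-12-hydroxy-1,11,14-trioxoicetexa-6,8,12,10(20)-tetraen-19,6-olide | CC(C)C1=C(O)C(=O)C2=C(C=C3OC(=O)[C@@]4(C)CCC(=O)C(=C2)[C@@H]34)C1=O | intermediate
19 | triol alcohol, hydroquinone form of the target (1R,4S,5R) | CC(C)c1c(O)c(O)c2c(C=C3OC(=O)[C@@]4(C)CC[C@@H](O)C(=C2)[C@@H]34)c1O | intermediate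
20 | (1R,4S,5R)-1,12-dihydroxy-11,14-dioxoicetexa-6,8,12,10(20)-tetraen-19,6-olide | CC(C)C1=C(O)C(=O)C2=C(C=C3OC(=O)[C@@]4(C)CC[C@@H](O)C(=C2)[C@@H]34)C1=O | target

**Totals**
Total step count: 12.
Longest linear sequence: 9 steps (steps 1–3 and 7–12, or steps 4–12).

**Steps most likely to fail**

Step 10 (proposed new method). The amine may be captured by conjugate addition to the acetate. The Michael addition may be slow because lactone formation demands the s-cis ester geometry. Intermolecular Friedel–Crafts alkylation or oligomerisation may outrun the seven-membered closure. Fallback with known chemistry, setting out from 13: amine catalysis alone (pyrrolidine, AcOH, CHCl3, no strong acid) should stop at the lactone aldehyde 14, which is isolated. HC(OMe)3 with pyridinium tosylate in MeOH converts it into the dimethyl acetal of the lactone aldehyde F1. SnCl4 in CH2Cl2 at −78 °C generates the oxocarbenium ion and closes ring B by acetal Friedel–Crafts alkylation to the 7-methoxy-6,7-dihydro tetracycle F2. TsOH in warm toluene eliminates methanol, and the sequence rejoins the route at 16.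

Step 7. Phosphine addition to the enone β-carbon next to the quaternary centre may be too slow, and the electron-rich, ortho-substituted aldehyde may add reversibly. Fallback, setting out from 10 and 4: thiolate-triggered tandem conjugate addition–aldol (Me2AlSPh, CH2Cl2, −78 °C, then 4) gives the β-phenylthio aldol F3. mCPBA at −78 °C gives the sulfoxide F4, whose thermal syn-elimination (toluene, 80 °C; the only β-hydrogen is at the ketone α-carbon) rejoins the route at 11.

Step 12. Hydride may attack the wrong face, conjugate reduction may compete, and at the hydroquinone oxidation level the C14 phenoxide may take over the acyl group of the enol lactone. Fallback, setting out from 16, so that neither quinone nor free phenol is present during the reduction: NaBH4/CeCl3·7H2O in MeOH at −78 °C gives the trimethoxy (1R)-alcohol F5. (NH4)2Ce(NO3)6 in MeCN/H2O at 0 °C oxidises the para-dimethoxy pair at C11/C14 to the quinone, giving the 12-O-methyl ether of the target F6. LiCl in DMF at 80 °C (SN2 demethylation of the vinylogous methyl ester) rejoins the route at 20.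

Further compounds
F1 | step 10 | dimethyl acetal of the lactone aldehyde (4S,5R; C6 epimers) | COC(OC)C1OC(=O)[C@@]2(C)CCC(=O)/C(=C/c3cc(OC)c(C(C)C)c(OC)c3OC)[C@@H]12
F2 | step 10 | 7-methoxy-6,7-dihydro tetracycle (4S,5R; C6 and C7 epimers) | CC(C)c1c(OC)c(OC)c2c(C(OC)C3OC(=O)[C@@]4(C)CCC(=O)C(=C2)[C@@H]34)c1OC
F3 | step 7 | β-phenylthio aldol, allyl 3-[hydroxy(4-isopropyl-2,3,5-trimethoxyphenyl)methyl]-1-methyl-4-oxo-2-(phenylthio)cyclohexane-1-carboxylate (quaternary centre as in 10; other centres as formed) | C=CCOC(=O)[C@]1(C)C(Sc2ccccc2)C(C(O)c2cc(OC)c(C(C)C)c(OC)c2OC)C(=O)CC1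
F4 | step 7 | sulfoxide of the β-phenylthio aldol (quaternary centre as in 10; other centres as formed) | C=CCOC(=O)[C@]1(C)C(S(=O)c2ccccc2)C(C(O)c2cc(OC)c(C(C)C)c(OC)c2OC)C(=O)CC1
F5 | step 12 | trimethoxy (1R)-alcohol, (1R,4S,5R)-1-hydroxy-11,12,14-trimethoxyicetexa-6,8,11,13,10(20)-pentaen-19,6-olide | CC(C)c1c(OC)c(OC)c2c(C=C3OC(=O)[C@@]4(C)CC[C@@H](O)C(=C2)[C@@H]34)c1OC
F6 | step 12 | 12-O-methyl ether of the target (1R,4S,5R) | CC(C)C1=C(OC)C(=O)C2=C(C=C3OC(=O)[C@@]4(C)CC[C@@H](O)C(=C2)[C@@H]34)C1=O
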